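The earlier runs and the new flask were generated by integration from invented constants.

A product cannot outrun partner if each product takes one partner.

| flask | left-handed substrate | right-handed substrate | partner | protic impurity | catalyst | remark | time |
|---|---|---|---|---|---|---|---|
| dawn | 5 mM | 5 mM | 0.80 equiv | 0.20 mM | 2.5 mol% | run made earlier |  |
| spring | 20 mM | 20 mM | 0.80 equiv | 0.20 mM | 2.5 mol% | run made earlier |  |
| summer | 10 mM | 10 mM | 0.80 equiv | 0.20 mM | 5 mol% | run made earlier |  |
| flask | 10 mM | 10 mM | 0.800 equiv | 0.200 mM | 2.5 mol% |  | 40 min |
- dawn (time / min: left-handed substrate / %, right-handed substrate / %, left-handed product / %): 2.00: 44.7, 50.0, 4.2; 3.00: 43.8, 49.6, 6.5; 5.00: 39.3, 47.7, 10.9; 8.00: 36.4, 48.0, 13.2; 15.0: 30.2, 46.5, 20.3; 25.0: 26.0, 45.3, 23.9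
- spring (time / min: left-handed substrate / %, right-handed substrate / %, left-handed product / %): 4.00: 19.9, 43.3, 30.8; 8.00: 18.4, 42.8, 31.9; 12.0: 18.2, 43.3, 32.9; 15.0: 18.2, 43.0, 32.5; 20.0: 18.7, 42.6, 32.8; 25.0: 17.6, 43.0, 33.1
- summer (time / min: left-handed substrate / %, right-handed substrate / %, left-handed product / %): 2.00: 29.1, 45.6, 21.2; 6.00: 21.8, 44.3, 28.7; 12.0: 19.1, 44.1, 30.8; 15.0: 19.0, 43.1, 31.8; 25.0: 18.2, 43.2, 31.9

(scatter of a reading: 0.5 percentage points)
* part of the left-handed substrate and right-handed substrate charged together that has reacted at 40 min
* excess of left-handed product over right-handed product in the product at 40 min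
* excess of right-handed substrate over left-handed substrate among what is left of the two at 40 min
- catalyst is single-handed; left-handed substrate and right-handed substrate are mirror images of each other, charged as a racemate, each of them at the stated concentration
- an excess is the difference of the two amounts in percent of their sum
- an excess is below zero if the other one leads

Two chemists argue over the flask. The timer treats the left-handed substrate as a pseudo-first-order decay. The last dawn reading gives a rate constant of 0.0262 min⁻¹. The flask has twice the catalyst of dawn, so the timer expects 6.17 % of left-handed substrate at 40 min. That is 43.8 % reacted from the left-handed side by itself. Dawn, the timer adds, was still moving at its last reading.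

The counter calls partner the limiting reagent. Let c be the reacted part of both substrates. The partner charge pays for c = 40.0 %, and that is the first answer. But summer stands at 38.6 % at its last reading. So go round again, and let the protic impurity take one partner each. The ceiling is 39.0 %: the conversion paid for by the partner that the protic impurity leaves. The timer's figure is more than this ceiling.

The counter also answers the point about dawn. Summer has the same substrate charge and more catalyst, so the flask at 40 min compares with summer near 20.0 min. Summer's left-handed substrate reads 19.0 % at 15.0 min and 18.2 % at 25.0 min.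

For the split, take the last summer readings. Right-handed minus left-handed substrate is D = 25 percentage points. Each product is what its substrate lost, so eP = D/c and eS = D/(1 − c). My reckoning is c = 39.0 %, eP = 64.1 % and eS = 41.0 %.

The forecast, on the counter's side, reads “points to partner running out, not catalyst death” and gives c = 38.8 %, eP = 64 % and eS = 40.5 %.

The flask gives c = 38.2 %, eP = 64.9 % and eS = 39.0 %.

    partner ⇌ dormant form (K = 1.80, k = 0.00500 min⁻¹)
    partner + protic impurity → quenched reagent (k = 69.0 M⁻¹ min⁻¹)
    partner + catalyst + left-handed substrate → catalyst + left-handed product (k = 1.10 × 10⁵ M⁻² min⁻¹)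
    partner + catalyst + right-handed substrate → catalyst + right-handed product (k = 16000 M⁻² min⁻¹)
    left-handed substrate ⇌ right-handed substrate (k = 3.80 × 10⁻⁴ min⁻¹)

At 40.0 min the flask keeps 0.18 % of its partner, with quenched reagent at 0.183 mM and dormant form at 0.164 mM. Taking these three from the charge, the ceiling of 39.0 % comes down to 38.2 %. A neighbour flask, with 2.00 equiv of partner, has a ceiling of 99.0 % and reaches c = 79.8 %. That flask is the timer's ground: at 40.0 min it keeps 14 % of its partner, and left-handed substrate is down to 0.187 %.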